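**Plan**

Ring B is numbered C1' (aryl ester oxygen), C2' (H), C3' (OH), C4' (CO2H), C5' (propyl), C6' (H); ring A is the 2,4-dihydroxy-6-pentylbenzoyl group.
Feature: ring B has oxygen on C1' and C3', a carboxyl on C4' and an alkyl on C5'. It is therefore the aromatized form of a 2,4-dioxo-6-propylcyclohexane-1-carboxylate, whose two oxygens differ: the C3' oxygen sits in a β-keto ester, the C1' oxygen does not.
Retrosynthesis: remove the three benzyl groups; take out the C4'=C5' unsaturation of ring B; cut the depside bond C(=O)–O(C1') to a ring-A acid chloride and the dione; cut the dione at C4'–C5' (Michael) and C1'–C2' (Claisen) to benzyl acetoacetate and benzyl (E)-hex-2-enoate; cut the ring-A carboxyl carbon back to olivetol (formylation).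
Forward: ring A is bought as olivetol and carried to the protected acid. Ring B is the only ring made: it is closed saturated, O-acylated at C1', aromatized across C4'–C5', and all benzyl groups are then removed together.
Stereochemistry: the target is achiral; the sp3 centres that arise at C4' and C5' are racemic, need no control and are erased on aromatization.

Key step: step 2

Remark: compounds 4, 5, 12, 13 and 14 are racemic and carry only transient sp3 centres, so their SMILES have no stereodescriptors; dione 5 is written as the diketone although it should exist largely as an enol.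

**Route**

Step 1
Reactants: 1 (E)-hex-2-enoic acid
Product: 2 benzyl (E)-hex-2-enoate
Conditions: BnBr, K2CO3, DMF, rt
Reagents that add atoms: benzyl bromide, BrCc1ccccc1
Why: Carboxylate O-alkylation (SN2 esterification) with benzyl bromide under K2CO3 is mild enough to leave the conjugated E double bond in place.

Step 2
Reactants: 2 benzyl (E)-hex-2-enoate; 3 benzyl acetoacetate
Product: 5 benzyl 2,4-dioxo-6-propylcyclohexane-1-carboxylate, via Michael adduct 4 (not isolated)
Conditions: NaOCH2Ph (1.05 equiv, 1 M in PhCH2OH), toluene, rt then 90 °C; then aq. HCl, 0 °C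
Reagents that add atoms: none
Why: Sodium benzyloxide deprotonates 3 at its central carbon and the stabilised enolate adds 1,4 to C3 of enoate 2 (bond C4'–C5') to give 4; proton exchange then brings up the methyl-ketone enolate, whose carbon attacks the enoate-derived benzyl ester (bond C1'–C2') and expels benzyloxide. The closest known reaction is the Michael–Claisen (Michael–Dieckmann) condensation of acetoacetic esters with crotonates, which gives dihydroorsellinates. Ring B closes in the 6-exo-trig mode, the enolate carbon attacking an ester carbonyl whose C=O lies outside the forming ring. The two new sp3 centres C4' and C5' need no control: C4' is epimerisable, the trans arrangement is expected under the equilibrating conditions, the material is racemic, and both centres become sp2 in step 7. The selectivity needed is regiochemical: the doubly activated carbon is the only soft carbon nucleophile available for the conjugate addition, and closure through the methyl carbon is the only Claisen path to a six-membered ring (any other enolate would close a four-membered ring); the matching benzyl alkoxide rules out ester scrambling, and the final deprotonation of the acidic dione pulls the preceding equilibria forward.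

Step 3
Reactants: 6 olivetol (5-pentylbenzene-1,3-diol)
Product: 8 2,4-dihydroxy-6-pentylbenzaldehyde, via aryl iminium chloride 7 (not isolated)
Conditions: POCl3, DMF, 0 °C to rt; then H2O, 0 to 50 °C
Reagents that add atoms: N,N-dimethylformamide, CN(C)C=O; water, O
Why: Vilsmeier–Haack formylation, in which the chloroiminium ion made from DMF and POCl3 attacks the resorcinol carbon para to one hydroxyl and ortho to the other (the crowded position between the two hydroxyls is the minor site, as with orcinol) and water hydrolyses the aryl iminium salt 7 to the aldehyde.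

Step 4
Reactants: 8 2,4-dihydroxy-6-pentylbenzaldehyde
Product: 9 2,4-bis(benzyloxy)-6-pentylbenzaldehyde
Conditions: BnBr, K2CO3, DMF, 60 °C
Reagents that add atoms: benzyl bromide, BrCc1ccccc1
Why: Williamson etherification of both phenols with benzyl bromide, with warming in DMF sufficing to alkylate the hydroxyl that is hydrogen-bonded to the formyl group.

Step 5
Reactants: 9 2,4-bis(benzyloxy)-6-pentylbenzaldehyde
Product: 10 2,4-bis(benzyloxy)-6-pentylbenzoic acid
Conditions: NaClO2, NaH2PO4, 35% H2O2, MeCN/H2O, 10 °C to rt
Reagents that add atoms: sodium chlorite, [Na+].[O-]Cl=O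
Why: Pinnick oxidation, in which chlorous acid adds to the aldehyde and fragments to the acid while H2O2 reduces the hypochlorous acid by-product, so that the electron-rich ring should not be chlorinated and the benzyl ethers stay untouched.

Step 6
Reactants: 10 2,4-bis(benzyloxy)-6-pentylbenzoic acid; 5 benzyl 2,4-dioxo-6-propylcyclohexane-1-carboxylate
Product: 12 benzyl 4-{[2,4-bis(benzyloxy)-6-pentylbenzoyl]oxy}-2-oxo-6-propylcyclohex-3-ene-1-carboxylate, via acid chloride 11 (not isolated)
Conditions: (COCl)2, cat. DMF, CH2Cl2, 0 °C to rt, evaporate; then 5, Et3N, CH2Cl2, 0 °C to rt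
Reagents that add atoms: none
Why: Acid chloride formation followed by O-acylation of a cyclic 1,3-dione enolate (enol ester formation), in which the triethylammonium enolate of 5 should take the acyl group on the oxygen at C1', remote from the C4' ester and C5' propyl groups, leaving the C3' carbonyl in the β-keto ester, and in which the absence of cyanide or DMAP should prevent an acyl shift to C2'.

Step 7
Reactants: 12 benzyl 4-{[2,4-bis(benzyloxy)-6-pentylbenzoyl]oxy}-2-oxo-6-propylcyclohex-3-ene-1-carboxylate
Product: 15 benzyl 4-{[2,4-bis(benzyloxy)-6-pentylbenzoyl]oxy}-2-hydroxy-6-propylbenzoate, via selenide 13 (not isolated), via selenoxide 14 (not isolated)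
Conditions: PhSeCl, pyridine, CH2Cl2, 0 °C to rt; aq. HCl wash; then 30% H2O2 (excess), CH2Cl2, 0 °C to rt
Reagents that add atoms: none
Why: α-Selenenylation of a β-keto ester followed by selenoxide syn-elimination, in which C4' is the only doubly activated carbon left once C2' is part of the enol ester, the PhSe group should enter anti to the C5' propyl group and hence syn to C5'–H, and the selenoxide 14 eliminates across C4'–C5' to a cyclohexadienone that tautomerises at once to the C3' phenol.

Step 8
Reactants: 15 benzyl 4-{[2,4-bis(benzyloxy)-6-pentylbenzoyl]oxy}-2-hydroxy-6-propylbenzoate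
Product: 16 4-[(2,4-dihydroxy-6-pentylbenzoyl)oxy]-2-hydroxy-6-propylbenzoic acid
Conditions: H2 (1 atm), 10% Pd/C, EtOAc, rt
Reagents that add atoms: none
Why: Catalytic hydrogenolysis over palladium on carbon cleaves the two benzyl ethers and the benzyl ester in one operation, while the aryl ester between rings A and B and both aromatic rings should be inert at 1 atm and rt.

**Compound list**

1 | (E)-hex-2-enoic acid | CCC/C=C/C(=O)O | starting material
2 | benzyl (E)-hex-2-enoate | CCC/C=C/C(=O)OCc1ccccc1 | intermediate
3 | benzyl acetoacetate (benzyl 3-oxobutanoate) | CC(=O)CC(=O)OCc1ccccc1 | starting material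
4 | dibenzyl 2-acetyl-3-propylpentanedioate (Michael adduct, racemic) | CCCC(CC(=O)OCc1ccccc1)C(C(C)=O)C(=O)OCc1ccccc1 | intermediate
5 | benzyl 2,4-dioxo-6-propylcyclohexane-1-carboxylate (racemic) | CCCC1CC(=O)CC(=O)C1C(=O)OCc1ccccc1 | intermediate
6 | olivetol (5-pentylbenzene-1,3-diol) | CCCCCc1cc(O)cc(O)c1 | starting material
7 | (2,4-dihydroxy-6-pentylbenzylidene)dimethyliminium chloride | CCCCCc1cc(O)cc(O)c1C=[N+](C)C.[Cl-] | intermediate
8 | 2,4-dihydroxy-6-pentylbenzaldehyde | CCCCCc1cc(O)cc(O)c1C=O | intermediate
9 | 2,4-bis(benzyloxy)-6-pentylbenzaldehyde | CCCCCc1cc(OCc2ccccc2)cc(OCc2ccccc2)c1C=O | intermediate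
10 | 2,4-bis(benzyloxy)-6-pentylbenzoic acid | CCCCCc1cc(OCc2ccccc2)cc(OCc2ccccc2)c1C(=O)O | intermediate
11 | 2,4-bis(benzyloxy)-6-pentylbenzoyl chloride | CCCCCc1cc(OCc2ccccc2)cc(OCc2ccccc2)c1C(=O)Cl | intermediate
12 | benzyl 4-{[2,4-bis(benzyloxy)-6-pentylbenzoyl]oxy}-2-oxo-6-propylcyclohex-3-ene-1-carboxylate (racemic) | CCCCCc1cc(OCc2ccccc2)cc(OCc2ccccc2)c1C(=O)OC1=CC(=O)C(C(=O)OCc2ccccc2)C(CCC)C1 | intermediate
13 | benzyl 4-{[2,4-bis(benzyloxy)-6-pentylbenzoyl]oxy}-2-oxo-1-(phenylselanyl)-6-propylcyclohex-3-ene-1-carboxylate (racemic) | CCCCCc1cc(OCc2ccccc2)cc(OCc2ccccc2)c1C(=O)OC1=CC(=O)C([Se]c2ccccc2)(C(=O)OCc2ccccc2)C(CCC)C1 | intermediate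
14 | benzyl 4-{[2,4-bis(benzyloxy)-6-pentylbenzoyl]oxy}-2-oxo-1-(phenylseleninyl)-6-propylcyclohex-3-ene-1-carboxylate (racemic) | CCCCCc1cc(OCc2ccccc2)cc(OCc2ccccc2)c1C(=O)OC1=CC(=O)C([Se](=O)c2ccccc2)(C(=O)OCc2ccccc2)C(CCC)C1 | intermediate
15 | benzyl 4-{[2,4-bis(benzyloxy)-6-pentylbenzoyl]oxy}-2-hydroxy-6-propylbenzoate | CCCCCc1cc(OCc2ccccc2)cc(OCc2ccccc2)c1C(=O)Oc1cc(O)c(C(=O)OCc2ccccc2)c(CCC)c1 | intermediate
16 | 4-[(2,4-dihydroxy-6-pentylbenzoyl)oxy]-2-hydroxy-6-propylbenzoic acid | CCCCCc1cc(O)cc(O)c1C(=O)Oc1cc(O)c(C(=O)O)c(CCC)c1 | target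

**Step count**

Total steps: 8.
Longest linear sequence: 6 steps (olivetol 6 through steps 3, 4, 5, 6, 7 and 8); the ring-B arm is steps 1 and 2 before the junction at step 6.

**Steps most likely to fail**

Step 6. The acyl group may go to the wrong atom (the oxygen on C3' or carbon C2'), or the di-ortho-substituted acid chloride may react too slowly and be lost to hydrolysis. The fallback sets out from 5 and 10 and comes back at 15, replacing steps 6 and 7; it aromatizes ring B before acylating it. Bromine (1 equiv) in DMF at 0 °C brominates the dione. Under the HBr formed, the bromine should settle at C4' as benzyl 1-bromo-2,4-dioxo-6-propylcyclohexane-1-carboxylate F1. On warming to about 60 °C this loses HBr across C4'–C5' and gives benzyl 2,4-dihydroxy-6-propylbenzoate F2. Acid 10 is then activated with trifluoroacetic anhydride in toluene at rt as 2,4-bis(benzyloxy)-6-pentylbenzoic trifluoroacetic anhydride F3, which esterifies the free C1' hydroxyl of F2 to give 15. The C3' hydroxyl is hydrogen-bonded to the ester carbonyl and should stay free, as is usual in depside esterifications.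

Step 7. Acyl transfer from the vinylogous anhydride (to pyridine, peroxide or C2'), sluggish selenenylation of a weakly enolised β-keto ester, or attack of electrophilic selenium on the electron-rich rings may erode the aromatization. The fallback sets out from 12 and comes back at 15; it dehydrogenates by hydride abstraction. Me3SiOTf and Et3N in CH2Cl2 at 0 °C should enolise the β-keto ester toward C4' and give benzyl 4-{[2,4-bis(benzyloxy)-6-pentylbenzoyl]oxy}-6-propyl-2-[(trimethylsilyl)oxy]cyclohexa-1,3-diene-1-carboxylate F4, a 5',6'-dihydroarene. DDQ in toluene at rt removes hydride from allylic C5' or C6' and then a proton, giving benzyl 4-{[2,4-bis(benzyloxy)-6-pentylbenzoyl]oxy}-6-propyl-2-[(trimethylsilyl)oxy]benzoate F5. Dilute aqueous HCl in THF cleaves the O–Si bond to 15.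

Step 2. Retro-Claisen loss of the acetyl group from adduct 4 by benzyloxide, drift of the enoate double bond out of conjugation, or reversible addition of benzyloxide to the enoate may drain material before the ring closes. The fallback sets out from 3 and comes back at 4, which is then closed to 5; it builds C4'–C5' as an alkene first. Knoevenagel condensation of 3 with butanal (cat. piperidine/AcOH, CH2Cl2, 0 °C) gives benzyl 2-acetylhex-2-enoate F6. The lithium enolate of benzyl acetate (LiN(iPr)2, THF, −78 °C) adds 1,4 to this doubly activated acceptor, forming C5'–C6' and, after a proton quench, isolated 4. Potassium tert-butoxide in THF (0 °C to rt), a base too hindered to attack the acetyl group, then effects the same C1'–C2' Claisen closure to 5.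

**Further compounds**

F1 | step 6 | benzyl 1-bromo-2,4-dioxo-6-propylcyclohexane-1-carboxylate | CCCC1CC(=O)CC(=O)C1(Br)C(=O)OCc1ccccc1
F2 | step 6 | benzyl 2,4-dihydroxy-6-propylbenzoate | CCCc1cc(O)cc(O)c1C(=O)OCc1ccccc1
F3 | step 6 | 2,4-bis(benzyloxy)-6-pentylbenzoic trifluoroacetic anhydride | CCCCCc1cc(OCc2ccccc2)cc(OCc2ccccc2)c1C(=O)OC(=O)C(F)(F)F
F4 | step 7 | benzyl 4-{[2,4-bis(benzyloxy)-6-pentylbenzoyl]oxy}-6-propyl-2-[(trimethylsilyl)oxy]cyclohexa-1,3-diene-1-carboxylate | CCCCCc1cc(OCc2ccccc2)cc(OCc2ccccc2)c1C(=O)OC1=CC(O[Si](C)(C)C)=C(C(=O)OCc2ccccc2)C(CCC)C1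
F5 | step 7 | benzyl 4-{[2,4-bis(benzyloxy)-6-pentylbenzoyl]oxy}-6-propyl-2-[(trimethylsilyl)oxy]benzoate | CCCCCc1cc(OCc2ccccc2)cc(OCc2ccccc2)c1C(=O)Oc1cc(O[Si](C)(C)C)c(C(=O)OCc2ccccc2)c(CCC)c1
F6 | step 2 | benzyl 2-acetylhex-2-enoate (E/Z mixture) | CCCC=C(C(C)=O)C(=O)OCc1ccccc1
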